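Numbering used throughout: chroman atoms are unprimed (O1, spiro C2, C3, C4, C4a, C5–C8, C8a); norbornane atoms are primed (C2' = C2, C1' the adjacent bridgehead, C3' the CMe2 carbon, C4' the far bridgehead, C7' the one-carbon bridge).

## The problem

Target 14 is a spirochroman in which C2 of the pyran ring (O1, C2, C3, C4, C4a, C8a) is also C2' of a 3',3'-dimethylnorbornane, and its benzene ring is fully substituted: O1 at C8a, hydroxyls at C5 and C7, formyl groups at C6 and C8, and C4 at C4a. There are four stereocentres: the bridgeheads C1' (R) and C4' (S), the spiro carbon C2 (R; O1 endo and C3 exo on the norbornane) and C4 (S; isobutyl on the pyran face that carries C3', hydrogen on the face that carries C1'). The bridgeheads are locked to each other and can control C2, because the exo face of a norbornan-2-one carbonyl is the one open to carbon nucleophiles; C2 in turn can control C4, because it shows a bridgehead CH to one face of the pyran ring and a CMe2 group to the other. The two formyl groups, each ortho to a phenol, are the least robust part and should arrive last. The C2–O1 bond is a tertiary ether on a 2-norbornyl carbon next to a quaternary centre, so ionisation there would start Wagner–Meerwein and Nametkin shifts and erase the spiro configuration; the bond should therefore not be made by substitution at C2 and should not meet strong acid. The enabling feature is the placement of the heteroatoms around C4: C8a is ortho to C4a, so a carbonyl at C4 activates a leaving group at C8a and acidifies C3, whereas the oxygens at C5 and C7 are meta to C8a and put no resonance donation on it. C2, finally, is at the oxidation level of a ketone whose oxygen can become O1.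

## Retrosynthesis

**14 to 13.** The C6–CHO and C8–CHO bonds are cut first. The aldehydes would not survive the organometallic, basic and reductive steps, and once removed they leave C6 and C8 as the only free arene positions of 13, each ortho to a phenol, so their return poses no regiochemical question. Carrying them in protected form would cost steps and would change the electronics of every earlier operation. Diphenol 13 is simpler by two carbonyl groups. The forward reaction must formylate twice without ionising C2–O1.

**13 to 12.** The C4–H and C3–H bonds and both O–benzyl bonds are cut, leading to 2H-chromene 12. This puts the creation of C4 into a hydrogenation that the spiro centre can steer, and the same operation frees both phenols. Carrying C4 as a stereocentre through ring construction would leave it without a control element. Chromene 12 has one stereocentre fewer. The forward step must deliver hydrogen syn from the C1' face.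

**12 to 9 and 10.** The C4–isobutyl bond is cut and the C3=C4 bond is traced back to a carbinol (11), so C4 becomes a ketone and the side chain becomes Grignard reagent 10. This is preferred over bringing the isobutyl group in with the aryl fragment, because the C4 carbonyl is exactly what the next disconnection needs. Chromanone 9 lacks the side chain and the alkene. The forward step must add a β-branched nucleophile to an electron-rich, peri-hindered, enolisable ketone and then lose water.

**9 to 6 and 2 (key disconnection).** The C2–C3 and O1–C8a bonds are cut, which splits the pyranone into fluoroacetophenone 6 and ketone 2. Three neighbouring cuts were weighed.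
- A Kabbe-type condensation of a hydroxyaryl ketone with 2 forms C2–O1 last, by conjugate addition to an alkylidene derivative of 2. That alkene is hard to form from a hindered ketone, and oxygen would arrive from the exo face, giving the wrong spiro epimer.
- Substitution at C2' by a phenol through a cation would also place oxygen exo and would rearrange the skeleton.
- A cycloaddition of an ortho-quinone methide to alkene 1 would be the shortest route of all. It leaves both C2 and C4 to the facial and endo/exo preferences of one thermal event, with no separate handle on either.

In the chosen cut the oxygen of 2 never leaves C2', the carbon nucleophile arrives exo, and each stereocentre is assigned to its own analysable step. The precursors are an achiral arene and a C9 ketone. The forward step must outrun retro-aldol cleavage by an intramolecular fluoride displacement.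

**6 to 5 and 4, then 5 to 3 and 4.** The two aryl C–O bonds are cut in turn. Removing the ortho ether of 6 gives difluoro ether 5 and benzyl alcohol 4; removing the para ether of 5 gives trifluoroacetophenone 3 and a second molecule of 4. Substitution is preferred over acylation of a preformed fluoro diether because the acetyl group is then already in place and directs the chemistry. Two separate displacements are preferred over one double displacement because each can be run in the medium that suits its position, dipolar aprotic for para and ethereal for ortho, and 5 can be purified in between. Each forward step must stop after one displacement, so that a single ortho fluoride is left in 6.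

**2 to 1.** The C2'=O bond is traced to the exocyclic C=CH2 bond of camphene 1, which supplies C1', C4' and the gem-dimethyl carbon C3' from the chiral pool. The forward step is an alkene cleavage that touches no stereocentre.

## Roads not taken

Alternative 1: The cut removes the C3–C4 and C4–isobutyl bonds and treats C4 as a dithiane carbon. The pieces are the endo-oxygen spiro-epoxide A1 (reachable from 2 by exo methylene transfer), 2-silyl-1,3-dithiane A2 and 1-iodo-2-methylpropane A3. In the forward key step lithiated A2 opens A1 at its CH2 carbon, a polar additive triggers a 1,4-Brook shift of silicon from carbon to the new tertiary alkoxide, and the regenerated dithiane anion is alkylated by A3 to give A4.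
- Merits: the C2–C3 bond comes from an irreversible substitution at a primary carbon, free of any retro-aldol problem. The oxygen stays on C2' as in the chosen plan. The tertiary alcohol emerges silylated, and three components join in one flask.
- Weak points: A4 contains no ring of the target beyond the norbornane and no arene. The dithiane must still be unmasked, an aryl group added at C4, the O1–C8a bond made on a hindered tertiary alcohol when no carbonyl activates the arene, and C4 deoxygenated with stereocontrol. The CH2 of A1 is neopentyl-like, the nucleophile is bulky, and A3 is β-branched and prone to elimination.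
- Comparison: this road is better in the certainty of the C2–C3 bond. The chosen plan sets against it that one C4 carbonyl serves as enolate source, as activator of the fluoride and as anchor for the side chain, which roughly halves the step count.

Alternative 2: The cut is the C3'–C4' bond of the norbornane. The precursor is chroman A5, whose C2 carries an isopropenyl and a cyclopent-3-enyl group. In the forward key step a metal hydride transfers a hydrogen atom to the isopropenyl group, the tertiary radical at C3' adds to one olefinic carbon of the cyclopentene (5-exo-trig), and a thiol reduces the C5' radical to give A6, the 5,7-dibenzyl ether of deformyl-14.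
- Merits: the chroman and C4 are settled before the bicycle exists. The quaternary C3' forms under mild radical conditions that benzyl ethers tolerate. The route does not depend on terpene supply and would give either enantiomer and ring analogues.
- Weak points: all absolute configuration must be created. C2 of A5 is a quaternary stereocentre with two carbon groups of similar size. The radical must choose between two diastereotopic olefinic carbons, only one of which puts O1 endo. Closure to a strained bicycle with adjacent quaternary carbons competes with simple reduction of the tertiary radical.
- Comparison: this road is better in flexibility. The chosen plan sets against it that C1', C4' and C3' are bought ready-made in 1, and the only stereochemical question left at the bicycle is the face of one carbonyl.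

Alternative 3: The cut is the C4–C4a bond. The precursor is tertiary propargyl aryl ether A7, obtained in principle from 2 by exo acetylide addition and O-arylation. In the forward key step a cationic monovalent gold catalyst activates the alkyne and the arene carbon ortho to oxygen attacks its distal carbon (6-endo-dig), giving A8, which is identical with chromene 12.
- Merits: 12 is reached with the isobutyl group already in place, so the addition to the deactivated ketone and the dehydration are avoided. Acetylide addition to 2 is irreversible and exo-selective, a more dependable C–C bond formation than a reversible aldol. The arene is symmetrical, so there is no regiochemical issue.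
- Weak points: the O1–C8a bond must be made by arylating a very hindered tertiary propargylic alkoxide with an electron-rich, unactivated aryl unit, for which displacement of a halide is not available. Substitution at C2' by a phenol through a propargylic cation would place oxygen exo and invite rearrangement. Tertiary propargylic aryl ethers can also ionise under gold catalysis.
- Comparison: this road is better in the endgame, being one operation shorter after ring formation. The chosen plan sets against it that O1 is the untouched ketone oxygen of 2 and that the aryl C–O bond forms by an activated, intramolecular fluoride displacement.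

Key step: step 4

Assumption: (1S,4R)-camphene 1 is taken to be available in high enantiomeric purity. If a lot falls short, crystallisation of ketone 9 would be the point at which to try enrichment.

## Route

Step 1
Reactants: 1 (1S,4R)-camphene
Product: 2 (1R,4S)-camphenilone [(1R,4S)-3,3-dimethylbicyclo[2.2.1]heptan-2-one]
Conditions: O3, CH2Cl2/MeOH, −78 °C; then Me2S, −78 °C → rt
Reagents that add atoms: ozone, [O-][O+]=O
Why: Ozonolysis of the 1,1-disubstituted exocyclic alkene with reductive work-up removes the methylene carbon as formaldehyde, and methanol traps the carbonyl oxide so that rearranged lactone by-products are held back. Neither bridgehead is touched and the ketone formed cannot enolise.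

Step 2
Reactants: 3 2',4',6'-trifluoroacetophenone; 4 benzyl alcohol
Product: 5 1-[4-(benzyloxy)-2,6-difluorophenyl]ethanone
Conditions: BnOH (1.05 equiv), NaH (1.0 equiv), THF, 0 °C; added slowly to 3 in DMF, −40 → 0 °C
Reagents that add atoms: none
Why: Nucleophilic aromatic substitution (SNAr) by preformed sodium benzyloxide: the acetyl group and the fluorines activate all three positions, and in a dipolar aprotic medium, where the cation is solvated and does not bridge to the carbonyl oxygen, the less hindered para fluoride should leave first. Slow addition of one equivalent of alkoxide to cold 3 holds the reaction at a single displacement and keeps enolisation of the methyl ketone down, and any ortho isomer is removed when 5 is purified.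

Step 3
Reactants: 5 1-[4-(benzyloxy)-2,6-difluorophenyl]ethanone; 4 benzyl alcohol
Product: 6 1-[2,4-bis(benzyloxy)-6-fluorophenyl]ethanone
Conditions: BnOH (1.1 equiv), NaH (1.05 equiv), THF, 0 → 40 °C
Reagents that add atoms: none
Why: Second SNAr, now at one of the two equivalent ortho fluorides, the only leaving groups left, so that no regiochemical question arises; in THF the sodium ion can bridge the carbonyl oxygen and the alkoxide, which helps ortho delivery. The product carries two donor oxygens conjugated with the acetyl group, which should make a third displacement much slower and leave one ortho fluoride in place.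

Step 4
Reactants: 6 1-[2,4-bis(benzyloxy)-6-fluorophenyl]ethanone; 2 (1R,4S)-camphenilone
Product: 9 (1'R,2R,4'S)-5,7-bis(benzyloxy)-3',3'-dimethylspiro[chromane-2,2'-norbornan]-4-one, via potassium enolate 7 (not isolated), via potassium aldolate 8 (not isolated)
Conditions: KN(SiMe3)2 (2.2 equiv), THF, −78 °C; then 2 (1.5 equiv), −78 °C → rt (40 °C if ring closure lags); aq NH4Cl at 0 °C
Reagents that add atoms: none
Why: KN(SiMe3)2 converts 6 fully into potassium enolate 7, which adds reversibly to the carbonyl of non-enolisable 2 from the exo face, the face that organomagnesium reagents take on this ketone, so that C3 becomes exo and the alkoxide oxygen of 8 endo. In 8 that oxygen lies six atoms from C8a and adds to it to give a Meisenheimer complex whose charge is taken up by the ortho acyl group; loss of fluoride makes the closure irreversible and drains the aldol equilibrium. The closest known reaction type is the chroman-4-one synthesis by intramolecular SNAr of 2-fluoroaryl β-hydroxy ketones, run here in tandem with the enolate aldol addition that produces the hydroxy ketone. The pyranone ring closes by a six-membered addition–elimination, 6-exo-trig when C8a=C8 is counted as the acceptor bond, and the cyclic transition state keeps the carbonyl near the arene plane so that its activation is felt. The spiro stereocentre C2 is controlled by the bridgeheads C1' and C4' of 2 through the exo preference of C–C bond formation, and because O1 is the original ketone oxygen no bond to C2 is broken afterwards. The step needs carbon attack on 2 to win over self-condensation of 7 and intermolecular fluoride displacement; complete enolisation (no neutral 6 left as electrophile), the 2,6-disubstitution that shields the aryl ketone, and the meta placement of both benzyloxy groups relative to fluorine (no resonance donation onto C8a) should secure this. The second equivalent of base holds product 9 as its enolate, out of reach of 7, and the cold quench as soon as 6 is consumed gives that enolate no time to open by β-elimination of the phenoxide.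

Step 5
Reactants: 9 (1'R,2R,4'S)-5,7-bis(benzyloxy)-3',3'-dimethylspiro[chromane-2,2'-norbornan]-4-one; 10 isobutylmagnesium bromide
Product: 12 (1'R,2S,4'S)-5,7-bis(benzyloxy)-3',3'-dimethyl-4-(2-methylpropyl)spiro[2H-chromene-2,2'-norbornane], via tertiary alcohol 11 (not isolated)
Conditions: 10 (3 equiv), CeCl3 (3 equiv), THF, −78 → 0 °C; aq NH4Cl; crude 11, PPTS (cat.), PhMe, 40 °C
Reagents that add atoms: none
Why: CeCl3-promoted Grignard 1,2-addition: the oxophilic additive, regarded here as an activator that is not consumed, tempers the basicity of the reagent and activates the electron-rich, peri-hindered C4 carbonyl, which should hold back enolisation at C3 and β-hydride reduction. Tertiary benzylic alcohol 11, flanked by three donor oxygens, should lose water by an E1 path under mild acid to the endocyclic, arene-conjugated C3=C4 alkene. C2 is not involved and keeps its configuration; its descriptor becomes S only because C3 is now sp2.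

Step 6
Reactants: 12 (1'R,2S,4'S)-5,7-bis(benzyloxy)-3',3'-dimethyl-4-(2-methylpropyl)spiro[2H-chromene-2,2'-norbornane]
Product: 13 (1'R,2R,4S,4'S)-3',3'-dimethyl-4-(2-methylpropyl)spiro[chromane-2,2'-norbornane]-5,7-diol
Conditions: H2 (1 atm), 10% Pd/C, EtOAc/EtOH, rt
Reagents that add atoms: none
Why: Heterogeneous catalytic hydrogenation (syn addition) of the trisubstituted styrene-type alkene, with hydrogenolysis of both benzyl ethers in the same operation. C4 is set by the spiro centre: the exo methyl group on C3' eclipses C3 and screens one face of C3=C4, whereas the other face carries only the bridgehead C1'–H, so hydrogen should arrive from the C1' face and leave the isobutyl group cis to C3' (4S).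

Step 7
Reactants: 13 (1'R,2R,4S,4'S)-3',3'-dimethyl-4-(2-methylpropyl)spiro[chromane-2,2'-norbornane]-5,7-diol
Product: 14 (1'R,2R,4S,4'S)-5,7-dihydroxy-3',3'-dimethyl-4-(2-methylpropyl)spiro[chromane-2,2'-norbornane]-6,8-dicarbaldehyde
Conditions: Cl2CHOMe (5 equiv), TiCl4 (6 equiv), CH2Cl2, −40 → 0 °C; then ice/1 M aq HCl
Reagents that add atoms: dichloromethyl methyl ether, COC(Cl)Cl; water, O
Why: Rieche formylation, carried out twice in one operation: titanium aryloxides formed from the two phenols direct the electrophile to C6 and C8, the only free positions and both ortho to a phenol, and aqueous hydrolysis of the α-chloro ethers releases the aldehydes. The temperature is kept low to spare the tertiary C2–O1 bond, whose endo orientation makes it the slower-ionising epimer. No stereocentre is touched.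

## Compound list

1 | (1S,4R)-camphene [(1S,4R)-2,2-dimethyl-3-methylidenebicyclo[2.2.1]heptane] | C=C1[C@@H]2CC[C@@H](C2)C1(C)C | starting material
2 | (1R,4S)-camphenilone [(1R,4S)-3,3-dimethylbicyclo[2.2.1]heptan-2-one] | O=C1[C@@H]2CC[C@@H](C2)C1(C)C | intermediate
3 | 2',4',6'-trifluoroacetophenone | CC(=O)c1c(F)cc(F)cc1F | starting material
4 | benzyl alcohol | OCc1ccccc1 | starting material
5 | 1-[4-(benzyloxy)-2,6-difluorophenyl]ethanone | CC(=O)c1c(F)cc(OCc2ccccc2)cc1F | intermediate
6 | 1-[2,4-bis(benzyloxy)-6-fluorophenyl]ethanone | CC(=O)c1c(F)cc(OCc2ccccc2)cc1OCc1ccccc1 | intermediate
7 | potassium 1-[2,4-bis(benzyloxy)-6-fluorophenyl]ethen-1-olate (formed in the flask, not isolated) | [K+].[O-]C(=C)c1c(F)cc(OCc2ccccc2)cc1OCc1ccccc1 | intermediate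
8 | potassium (1R,2R,4S)-2-{2-[2,4-bis(benzyloxy)-6-fluorophenyl]-2-oxoethyl}-3,3-dimethylbicyclo[2.2.1]heptan-2-olate, alkoxide oxygen endo (formed in the flask, not isolated) | O=C(C[C@@]1([O-])[C@@H]2CC[C@@H](C2)C1(C)C)c1c(F)cc(OCc2ccccc2)cc1OCc1ccccc1.[K+] | intermediate
9 | (1'R,2R,4'S)-5,7-bis(benzyloxy)-3',3'-dimethylspiro[chromane-2,2'-norbornan]-4-one, O1 endo | O=C1C[C@@]2(Oc3cc(OCc4ccccc4)cc(OCc4ccccc4)c31)[C@@H]1CC[C@@H](C1)C2(C)C | intermediate
10 | isobutylmagnesium bromide | CC(C)C[Mg]Br | starting material
11 | (1'R,2R,4'S)-5,7-bis(benzyloxy)-3',3'-dimethyl-4-(2-methylpropyl)spiro[chromane-2,2'-norbornan]-4-ol, both C4 epimers (crude, not isolated) | CC(C)CC1(O)C[C@@]2(Oc3cc(OCc4ccccc4)cc(OCc4ccccc4)c31)[C@@H]1CC[C@@H](C1)C2(C)C | intermediate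
12 | (1'R,2S,4'S)-5,7-bis(benzyloxy)-3',3'-dimethyl-4-(2-methylpropyl)spiro[2H-chromene-2,2'-norbornane] | CC(C)CC1=C[C@@]2(Oc3cc(OCc4ccccc4)cc(OCc4ccccc4)c31)[C@@H]1CC[C@@H](C1)C2(C)C | intermediate
13 | (1'R,2R,4S,4'S)-3',3'-dimethyl-4-(2-methylpropyl)spiro[chromane-2,2'-norbornane]-5,7-diol | CC(C)C[C@H]1C[C@@]2(Oc3cc(O)cc(O)c31)[C@@H]1CC[C@@H](C1)C2(C)C | intermediate
14 | (1'R,2R,4S,4'S)-5,7-dihydroxy-3',3'-dimethyl-4-(2-methylpropyl)spiro[chromane-2,2'-norbornane]-6,8-dicarbaldehyde | CC(C)C[C@H]1C[C@@]2(Oc3c(C=O)c(O)c(C=O)c(O)c31)[C@@H]1CC[C@@H](C1)C2(C)C | target

## Step count and least certain steps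

Total: 7 steps. Longest linear sequence: 6 steps (steps 2, 3, 4, 5, 6, 7 from 3); the branch from 1 joins at step 4 and runs through 5 steps (1, 4, 5, 6, 7). Steps 1 to 3 are regarded as lower risk; the two fluoride displacements are run separately so that each can be held at a single substitution and 5 can be purified before the second.

**Step 4 (key step).** Two things are most likely to go wrong.
- The reaction may stall or be diverted. The aldol equilibrium with a ketone flanked by a bridgehead and a quaternary carbon lies far on the side of 7 and 2. The arene is also a less willing acceptor than a simple 2-fluoroacetophenone, because its two benzyloxy groups are conjugated with the carbonyl. The temperature needed for ring closure may therefore let self-condensation or intermolecular fluoride displacement compete.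
- The spiro configuration may be lost. Under Curtin–Hammett conditions a minor exo-alkoxide aldolate could cyclise faster than 8, and prolonged exposure to base could open the enolate of 9 by β-elimination of the phenoxide and reclose it from either face.

The fallback sets out from 6 and 2 and returns at 9. It separates the two bond formations. Compound 6 would be enolised with LiN(iPr)2 (THF, −78 °C), the lithium enolate transmetalated with anhydrous CeCl3 and combined with 2 at −78 °C. A cold quench with acetic acid should then give the β-hydroxy ketone 1-[2,4-bis(benzyloxy)-6-fluorophenyl]-2-[(1R,2R,4S)-2-hydroxy-3,3-dimethylbicyclo[2.2.1]heptan-2-yl]ethanone F1 under kinetic, exo-selective control, since a cerium aldolate resists retro-aldol cleavage far better than a potassium one. Purified F1 would be closed in a second flask by brief treatment with KOtBu in THF at 0 °C. Any retro-aldol cleavage at that stage only regenerates the partners of step 4.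

**Step 6.** The most likely failure is poor or reversed facial selectivity in the delivery of hydrogen to C3=C4. The half-chair of the chromene can place either C1' or C3' pseudoaxial, and palladium can move the double bond to the exocyclic position before reducing it. Both effects would erode the bias of the eclipsing exo methyl group.

The fallback sets out from 9 and returns at 13. It forms C4 by a C–C bond instead of a C–H bond, which inverts the stereochemical consequence of a given facial preference: a carbon nucleophile entering on a face leaves the side chain on that face, whereas hydrogen entering there leaves it on the other. Ketone 9 would be reduced with NaBH4 (MeOH/THF, 0 °C) to (1'R,2R,4'S)-5,7-bis(benzyloxy)-3',3'-dimethylspiro[chromane-2,2'-norbornan]-4-ol F2 (C4 epimers, of no consequence). F2 would be ionised with BF3·OEt2 in CH2Cl2 at −78 °C in the presence of excess methallyltrimethylsilane (Hosomi–Sakurai-type trapping of the dialkoxy-stabilised benzylic cation) to give (1'R,2R,4S,4'S)-5,7-bis(benzyloxy)-3',3'-dimethyl-4-(2-methylprop-2-en-1-yl)spiro[chromane-2,2'-norbornane] F3. Hydrogenation of F3 over 10% Pd/C would saturate the side-chain alkene, which creates no stereocentre, and remove both benzyl groups to give 13. This answers the case in which the C3' face proves to be the open one. If selectivity is merely low in both modes, the C4 epimers of 13 would have to be separated.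

**Step 5.** The most likely failure is enolisation of 9 at C3 and β-hydride transfer from the branched Grignard reagent in place of addition, because the carbonyl is deactivated by three donor oxygens and crowded by the C5 benzyloxy group. A secondary risk is acid-induced opening of the allylic tertiary ether during dehydration.

The fallback sets out from 9 and returns at 12. It turns the ease of enolisation to use. Deprotonation with KN(SiMe3)2 and trapping with PhNTf2 (THF, −78 °C) should give the enol triflate (1'R,2S,4'S)-5,7-bis(benzyloxy)-3',3'-dimethylspiro[2H-chromene-2,2'-norbornan]-4-yl trifluoromethanesulfonate F4. Negishi coupling of F4 with isobutylzinc bromide (prepared from 10 and ZnBr2; PdCl2(dppf), THF, 50 °C; oxidative addition to zerovalent palladium, transmetalation, reductive elimination) would give 12 directly, with no carbinol and no acid.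

**Step 7.** The most likely failures are ionisation of the C2–O1 bond, once TiCl4 can chelate between O1 and a newly installed C8 formyl group, with ensuing skeletal rearrangement, and stalling after the first formylation because the ring is then deactivated.

The fallback sets out from 13 and returns at 14. It replaces electrophilic formylation by halogen–metal exchange. Dibromination of 13 with NBS (2 equiv, MeCN, −20 °C) should give (1'R,2R,4S,4'S)-6,8-dibromo-3',3'-dimethyl-4-(2-methylpropyl)spiro[chromane-2,2'-norbornane]-5,7-diol F5. Protection with MOMCl and iPr2NEt would give the 5,7-bis(methoxymethyl) ether F6. Twofold bromine–lithium exchange with t-BuLi (Et2O/THF, −78 °C) and quenching with DMF would give the bis(methoxymethyl)-protected dialdehyde F7. Brief treatment with aqueous HCl in methanol would then release 14.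

## Further compounds

F1 | step 4 | 1-[2,4-bis(benzyloxy)-6-fluorophenyl]-2-[(1R,2R,4S)-2-hydroxy-3,3-dimethylbicyclo[2.2.1]heptan-2-yl]ethanone (hydroxyl endo) | O=C(C[C@@]1(O)[C@@H]2CC[C@@H](C2)C1(C)C)c1c(F)cc(OCc2ccccc2)cc1OCc1ccccc1
F2 | step 6 | (1'R,2R,4'S)-5,7-bis(benzyloxy)-3',3'-dimethylspiro[chromane-2,2'-norbornan]-4-ol (C4 epimers) | OC1C[C@@]2(Oc3cc(OCc4ccccc4)cc(OCc4ccccc4)c31)[C@@H]1CC[C@@H](C1)C2(C)C
F3 | step 6 | (1'R,2R,4S,4'S)-5,7-bis(benzyloxy)-3',3'-dimethyl-4-(2-methylprop-2-en-1-yl)spiro[chromane-2,2'-norbornane] | C=C(C)C[C@H]1C[C@@]2(Oc3cc(OCc4ccccc4)cc(OCc4ccccc4)c31)[C@@H]1CC[C@@H](C1)C2(C)C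
F4 | step 5 | (1'R,2S,4'S)-5,7-bis(benzyloxy)-3',3'-dimethylspiro[2H-chromene-2,2'-norbornan]-4-yl trifluoromethanesulfonate | O=S(=O)(OC1=C[C@@]2(Oc3cc(OCc4ccccc4)cc(OCc4ccccc4)c31)[C@@H]1CC[C@@H](C1)C2(C)C)C(F)(F)F
F5 | step 7 | (1'R,2R,4S,4'S)-6,8-dibromo-3',3'-dimethyl-4-(2-methylpropyl)spiro[chromane-2,2'-norbornane]-5,7-diol | CC(C)C[C@H]1C[C@@]2(Oc3c(Br)c(O)c(Br)c(O)c31)[C@@H]1CC[C@@H](C1)C2(C)C
F6 | step 7 | (1'R,2R,4S,4'S)-6,8-dibromo-5,7-bis(methoxymethoxy)-3',3'-dimethyl-4-(2-methylpropyl)spiro[chromane-2,2'-norbornane] | CC(C)C[C@H]1C[C@@]2(Oc3c(Br)c(OCOC)c(Br)c(OCOC)c31)[C@@H]1CC[C@@H](C1)C2(C)C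
F7 | step 7 | (1'R,2R,4S,4'S)-5,7-bis(methoxymethoxy)-3',3'-dimethyl-4-(2-methylpropyl)spiro[chromane-2,2'-norbornane]-6,8-dicarbaldehyde | CC(C)C[C@H]1C[C@@]2(Oc3c(C=O)c(OCOC)c(C=O)c(OCOC)c31)[C@@H]1CC[C@@H](C1)C2(C)C
A1 | alternative 1 | (1R,2R,4S)-3,3-dimethylspiro[bicyclo[2.2.1]heptane-2,2'-oxirane] (oxygen endo, CH2 exo) | C1O[C@@]12[C@@H]3CC[C@@H](C3)C2(C)C
A2 | alternative 1 | 2-(tert-butyldimethylsilyl)-1,3-dithiane | CC(C)(C)[Si](C)(C)C1SCCCS1
A3 | alternative 1 | 1-iodo-2-methylpropane | CC(C)CI
A4 | alternative 1 | 2-isobutyl-2-{[(1R,2R,4S)-2-(tert-butyldimethylsilyloxy)-3,3-dimethylbicyclo[2.2.1]heptan-2-yl]methyl}-1,3-dithiane (silyloxy endo) | CC(C)CC1(C[C@@]2(O[Si](C)(C)C(C)(C)C)[C@@H]3CC[C@@H](C3)C2(C)C)SCCCS1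
A5 | alternative 2 | (2R,4S)-5,7-bis(benzyloxy)-2-(cyclopent-3-en-1-yl)-4-(2-methylpropyl)-2-(prop-1-en-2-yl)chromane | CC(C)C[C@H]1C[C@](C(C)=C)(C2CC=CC2)Oc2cc(OCc3ccccc3)cc(OCc3ccccc3)c21
A6 | alternative 2 | (1'R,2R,4S,4'S)-5,7-bis(benzyloxy)-3',3'-dimethyl-4-(2-methylpropyl)spiro[chromane-2,2'-norbornane] | CC(C)C[C@H]1C[C@@]2(Oc3cc(OCc4ccccc4)cc(OCc4ccccc4)c31)[C@@H]1CC[C@@H](C1)C2(C)C
A7 | alternative 3 | (1R,2R,4S)-2-[3,5-bis(benzyloxy)phenoxy]-3,3-dimethyl-2-(4-methylpent-1-yn-1-yl)bicyclo[2.2.1]heptane (aryloxy endo) | CC(C)CC#C[C@@]1(Oc2cc(OCc3ccccc3)cc(OCc3ccccc3)c2)[C@@H]2CC[C@@H](C2)C1(C)C
A8 | alternative 3 | (1'R,2S,4'S)-5,7-bis(benzyloxy)-3',3'-dimethyl-4-(2-methylpropyl)spiro[2H-chromene-2,2'-norbornane] (identical with 12) | CC(C)CC1=C[C@@]2(Oc3cc(OCc4ccccc4)cc(OCc4ccccc4)c31)[C@@H]1CC[C@@H](C1)C2(C)C
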